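## Structural features

The target is a bicyclo[8.4.0]tetradecane: six-membered ring A (C1, C10–C14) is trans-fused through C1–C10 to a ten-membered carbocycle (C1–C10) that holds a 5Z trisubstituted olefin. A γ-lactone (C7–O–C19–C17–C8) is fused to the large ring at C7–C8. Nine stereocentres are present: C14–C1–C2 and C7–C8–C9–C10 form two contiguous runs joined through the ring fusion, C17 sits on the lactone and C4 is an isolated allylic centre. C1 is quaternary (methyl-bearing) and C8 is a tertiary carbinol flanked by C7, C9 and C17. Five oxygens must be told apart: acetates at C4, C9 and C14, an isobutyrate at C2 and a free tertiary hydroxyl at C8. Fragile features are the β-hydroxy-γ-lactone (retro-aldol, elimination), the allylic C–O bonds at C4 and C7 on either side of the Z olefin, the exocyclic C11 methylene (migration) and the 1,3-related oxygens at C2/C14 and C2/C4 (acyl migration). The real difficulty is to close the ten-membered ring at the hindered quaternary C1 with control of C1 and C2, and then to acylate O2 and O14 differently. The key step uses the fact that C1 lies between the oxygenated carbons C14 (ring A) and C2 (large ring): with C14 as a ketone this is an aldol retron, and a bromide on C1 gives the enolate at the fully substituted carbon without any regiochemical choice.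

## Logic of the disconnections

41 ⇒ 40 ⇒ 39. The acetates at O4 and O14 are removed first, then O4 and O8 are masked as silyl ethers. No C–C bond is cut; the gain is that O2 (isobutyrate), O9 (acetate), O4, O8 and O14 are all distinguishable. The demand on the forward steps is that the tertiary O8 stays free when O4 and O14 are acetylated together.

39 ⇒ 38. The C14–H bond and the O2 acyl bond are removed together (1,3-anti diol monoester retron). This leaves a β-hydroxy ketone and means one step must both deliver hydride to C14 on the same face as O2 and put the isobutyryl group on O2 only.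

38 ⇒ 36. The C1–C2 bond is cut (aldol retron across C14–C1–C2). This opens the ten-membered ring and removes the stereocentres C1 and C2, leaving a ring A bromo ketone with the fully built C9–C2 chain on C10. The forward step must close a ten-membered ring at a quaternary carbon, anti to the C9 arm and with one aldehyde face.

36 ⇒ 34 ⇒ 32. The aldehyde is traced to a protected primary alcohol and the C1–Br bond to the parent ketone. The demand is bromination at the more substituted α-carbon in the presence of three alkenes.

32 ⇒ 31 ⇒ 30 ⇒ 29 ⇒ 28. Functional group changes only: C14 ketone from a dimethyl ketal, O9 acetate from the free carbinol, C11 methylene from a ketone, C12–C13 from an enone. The gain is that 28 is an aldol retron at C9–C10 with a regiodefined enolate. The demand is methylenation next to an epimerisable, β-oxygenated centre.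

28 ⇒ 25 + 23. The C9–C10 bond is cut. This is the convergent union of ring A with the whole side chain and sets C9 and C10. The forward aldol must be syn and must occur trans to the methyl group on the neighbouring ring carbon.

25 ⇒ 24. The C1–C15 bond (ring methyl) is cut, leaving an achiral dienone ketal. The forward conjugate addition must be enantioselective, since this centre relays its configuration to C10.

23 ⇒ 22 ⇒ 20 ⇒ 18. The C9 aldehyde is traced to a primary silyl ether, the C17 configuration to an enolate protonation, and the C17–C18 bond to an enolate methylation. The demand is face control on a lactone enolate next to the quaternary C8.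

18 ⇒ 17 ⇒ 16 ⇒ 15 ⇒ 12 + 14. The C4–C5 bond is cut (alkenyl metal plus aldehyde), and C4 is set separately through the enone. The vinyl iodide must couple with retention of the Z geometry in the presence of the lactone.

12 ⇒ 11 ⇒ 10 ⇒ 9. The lactone C7–O bond is traced to opening of an epoxide by the C19 ester with inversion at C7, and the epoxide to an allylic alcohol. C7 and C8 then follow from olefin geometry plus one reagent-controlled epoxidation.

9 ⇒ 8 ⇒ 7 + 4, with 7 ⇒ 5 + 6 and 4 ⇒ 3 ⇒ 1. The C7=C8 olefin is cut to a phosphonate and an enal, the phosphonate to two commercial esters, and the enal to a butynol. The forward olefination must give the E isomer and the hydroalumination the Z iodide.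

## Other disconnections considered

Alternative 1: The cut is through C1–C14 and C10–C11 of ring A, a [4+2] retron. The forward key step would be an endo Diels–Alder reaction between a 2-methyl enal and a 1-silyloxy diene, giving the cyclohexene A1. In its favour, ring A, the quaternary C1, C10 and C14 would be made in one concerted step. Their relative configuration would follow from the two olefin geometries and the endo rule, and the C14 oxygen would arrive with its final configuration. Against it here, the ten-membered ring, the lactone and C2 remain unsolved, so a second ring-closing strategy is still needed. C11 arrives as an sp3 carbon bearing a protected hydroxymethyl group, and the C12=C13 olefin must be saturated later beside other alkenes. On structure, A1 is the better answer for C1 and C14: the chosen plan sets C1 in the macrocyclisation, its least certain element, and C14 by a directed reduction. On mechanism, the cycloaddition is more predictable than a ten-membered aldol closure. On step economy, it reaches ring A in fewer steps than the chosen route reaches 25 plus its later ring A adjustments, which is a point in its favour. Overall it should be equal or longer, because the chain must be grown from two one-carbon stubs and the large ring closed at another bond.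

Alternative 2: The cut is through C7–C8 and the lactone C19–O bond. The forward key step would be a SmI2 pinacol coupling of the C7 enal carbonyl with the C8 ketone of an α-methyl β-keto ester, followed by lactonisation of the C7 alkoxide, giving A2. In its favour, one operation would close both rings and create C7 and C8. All acyl groups at O2, O4 and O14 would already be in place, and A2 would be two steps from 41. On post-cyclisation step count and on avoiding late differentiation of O2 and O14 this alternative is the better one. Against it here, the C8 ketone carries a silyloxy group on C9, and α-oxygenated ketones are cleaved reductively by SmI2. The enal ketyl is an allyl radical that can couple at C5 or lose the Z geometry. The β-keto ester is enolisable, so C17 would have to be set afterwards. The facial course of a ten-membered pinacol closure relative to C9 and C10 is open. On mechanism, both plans rely on SmI2, but in the chosen plan the C–Br bond is the most easily reduced site, whereas here two carbonyl reductions must outrun C–O cleavage. On structure, the chosen plan makes the lactone early and stereospecifically; the alternative makes it late and under less control.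

Alternative 3: The cut reconnects C2 to C9, so the ten-membered ring becomes an eight-membered ring fused to a cyclobutane-1,2-diol in a six-four-eight tricycle. The forward key step would be glycol cleavage with Pb(OAc)4, which breaks C2–C9 and releases the trione A3. In its favour, the medium ring would arise by strain-releasing fragmentation of a rigid precursor, with no entropic penalty, and the trans fusion and the quaternary C1 would be fixed beforehand. On certainty of ring formation this alternative is the better one. Against it here, A3 is almost a bare carbocycle. It lacks the C5 methyl, the oxygens at C4, C7 and C8 and all lactone carbons, carries a silyloxy group instead of the methylene at C11, and has three ketones (C2, C9, C14) to distinguish. The tertiary carbinol, the lactone and the trisubstituted olefin would have to be built on a flexible ten-membered ring. On structure, the chosen plan brings C2–C9 fully functionalised before ring closure. On mechanism, fragmentation is more reliable than the aldol. On step economy the alternative should be much longer after its key step. The two are equal in one respect: both leave a C14 ketone that needs a stereoselective reduction.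

Key step: step 26

Remarks on the chemistry (assumptions):
- Compounds 36 and 38 correspond to 41 atom by atom, and every shared stereocentre has the same configuration. The one design change is at C4. An acetate there would be β to the aldehyde and 1,3 to the C2 alkoxide formed in the aldol, so it could be lost by E1cB elimination or shift from O4 to O2. C4 is therefore carried as a tert-butyldimethylsilyl ether and acetylated at the end together with O14.
- The C1 bromide in 34–36 is written as the 1R epimer expected from attack anti to the C9 arm; the 1S epimer would serve equally, since both give enolate 37.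
- The phosphoramidite enantiomer in step 17 is taken to be the one that gives 5R in 25.
- In later names the locants C1–C20 are those of 41.

## Route

Step 1
Reactants: 1 but-2-yn-1-ol
Product: 3 (2Z)-3-iodobut-2-en-1-ol, via cyclic sodium alkenylalanate 2 (not isolated)
Conditions: NaAlH2(OCH2CH2OMe)2, THF, 0 °C to rt; then I2, THF, −78 °C to rt
Reagents that add atoms: iodine, II
Why: Hydroxyl-directed trans-hydroalumination of the propargylic alcohol puts aluminium on C3 cis to the carbinol carbon, and iodinolysis with retention gives the Z vinyl iodide. This fixes the later 5Z geometry (iodine marks C5, the carbinol carbon becomes C7).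

Step 2
Reactants: 3 (2Z)-3-iodobut-2-en-1-ol
Product: 4 (2Z)-3-iodobut-2-enal
Conditions: MnO2, CH2Cl2, rt
Reagents that add atoms: none
Why: Allylic oxidation with activated MnO2 stops at the enal and leaves the vinyl iodide alone; the aldehyde should be used at once because Z β-iodo enals isomerise on standing.

Step 3
Reactants: 5 triethyl phosphonoacetate; 6 tert-butyl bromoacetate
Product: 7 4-tert-butyl 1-ethyl 2-(diethoxyphosphoryl)butanedioate
Conditions: NaH, THF, 0 °C to rt
Reagents that add atoms: none
Why: SN2 C-alkylation of the sodium phosphonoacetate anion by an α-bromo ester gives the phosphonosuccinate with two different esters; excess 5 suppresses dialkylation.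

Step 4
Reactants: 7 4-tert-butyl 1-ethyl 2-(diethoxyphosphoryl)butanedioate; 4 (2Z)-3-iodobut-2-enal
Product: 8 4-tert-butyl 1-ethyl (2E)-2-[(2Z)-3-iodobut-2-en-1-ylidene]butanedioate
Conditions: NaH, THF, 0 °C; aldehyde added at −78 °C, then 0 °C
Reagents that add atoms: none
Why: Horner–Wadsworth–Emmons olefination; phosphonoacetates with a primary α-substituent give the E trisubstituted acrylate, with the aldehyde residue trans to the ethyl ester (C6 cis to C17). 1,2-Addition to the enal should be faster than attack at the iodinated β-carbon.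

Step 5
Reactants: 8 4-tert-butyl 1-ethyl (2E)-2-[(2Z)-3-iodobut-2-en-1-ylidene]butanedioate
Product: 9 tert-butyl (3E,5Z)-3-(hydroxymethyl)-6-iodohepta-3,5-dienoate
Conditions: i-Bu2AlH (2.2 equiv), CH2Cl2, −78 °C
Reagents that add atoms: none
Why: i-Bu2AlH reduces the conjugated ethyl ester to the allylic alcohol at low temperature while the hindered tert-butyl ester survives; both olefin geometries are untouched.

Step 6
Reactants: 9 tert-butyl (3E,5Z)-3-(hydroxymethyl)-6-iodohepta-3,5-dienoate
Product: 10 tert-butyl 2-[(2R,3R)-2-(hydroxymethyl)-3-[(1Z)-2-iodoprop-1-en-1-yl]oxiran-2-yl]acetate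
Conditions: Ti(Oi-Pr)4 (cat.), D-(−)-diethyl tartrate (cat.), t-BuOOH, 4 Å molecular sieves, CH2Cl2, −20 °C
Reagents that add atoms: tert-butyl hydroperoxide, CC(C)(C)OO
Why: Sharpless asymmetric epoxidation of a trisubstituted E allylic alcohol, a very reliable substrate class; the D-(−)-tartrate delivers oxygen to the face that gives the 2R,3R epoxide (C8 directly, C7 after inversion). Only the olefin bound to titanium through the allylic hydroxyl reacts; the vinyl iodide is remote.

Step 7
Reactants: 10 tert-butyl 2-[(2R,3R)-2-(hydroxymethyl)-3-[(1Z)-2-iodoprop-1-en-1-yl]oxiran-2-yl]acetate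
Product: 11 (4R,5S)-4-hydroxy-4-(hydroxymethyl)-5-[(1Z)-2-iodoprop-1-en-1-yl]oxolan-2-one
Conditions: CF3CO2H, CH2Cl2, 0 °C
Reagents that add atoms: none
Why: Acid activates the epoxide, and the tert-butyl ester carbonyl opens it at the allylic carbon C7 with inversion, then loses isobutene. Attack at C8 would give a β-lactone, so the γ-lactone forms with the C8 hydroxyl cis to the alkenyl group; C7 and C8 follow stereospecifically from olefin geometry and epoxide configuration.

Step 8
Reactants: 11 (4R,5S)-4-hydroxy-4-(hydroxymethyl)-5-[(1Z)-2-iodoprop-1-en-1-yl]oxolan-2-one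
Product: 12 (4R,5S)-5-[(1Z)-2-iodoprop-1-en-1-yl]-4-(triethylsilyloxy)-4-[(triethylsilyloxy)methyl]oxolan-2-one
Conditions: Et3SiOTf, 2,6-lutidine, CH2Cl2, −78 to 0 °C
Reagents that add atoms: triethylsilyl trifluoromethanesulfonate, CC[Si](CC)(CC)OS(=O)(=O)C(F)(F)F
Why: The silyl triflate silylates both the primary and the tertiary hydroxyl; the tertiary ether protects O8 to the end, and the primary one is the latent C9 aldehyde.

Step 9
Reactants: 13 3-[(4-methoxyphenyl)methoxy]propan-1-ol
Product: 14 3-[(4-methoxyphenyl)methoxy]propanal
Conditions: Dess–Martin periodinane, CH2Cl2, rt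
Reagents that add atoms: none
Why: Dess–Martin oxidation of a primary alcohol to the aldehyde under neutral conditions; the benzylic ether is inert.

Step 10
Reactants: 12 bis(triethylsilyl) vinyl iodide lactone; 14 3-[(4-methoxyphenyl)methoxy]propanal
Product: 15 (4R,5S)-5-[(1Z,3RS)-3-hydroxy-5-[(4-methoxyphenyl)methoxy]-2-methylpent-1-en-1-yl]-4-(triethylsilyloxy)-4-[(triethylsilyloxy)methyl]oxolan-2-one
Conditions: CrCl2 (excess), NiCl2 (cat.), DMSO, rt
Reagents that add atoms: none
Why: Nozaki–Hiyama–Kishi coupling: the alkenylchromium forms from the vinyl iodide with retention of the Z geometry and adds to the aldehyde chemoselectively beside the lactone and silyl ethers, making C4–C5. No control at C4 is expected here; it is set in steps 11 and 12.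

Step 11
Reactants: 15 allylic alcohol (both C4 epimers)
Product: 16 (4R,5S)-5-[(1Z)-5-[(4-methoxyphenyl)methoxy]-2-methyl-3-oxopent-1-en-1-yl]-4-(triethylsilyloxy)-4-[(triethylsilyloxy)methyl]oxolan-2-one
Conditions: Dess–Martin periodinane, pyridine, CH2Cl2, 0 °C to rt
Reagents that add atoms: none
Why: Buffered Dess–Martin oxidation converges both C4 epimers into one enone without touching the silyl ethers or the olefin geometry.

Step 12
Reactants: 16 Z enone
Product: 17 (4R,5S)-5-[(1Z,3R)-3-hydroxy-5-[(4-methoxyphenyl)methoxy]-2-methylpent-1-en-1-yl]-4-(triethylsilyloxy)-4-[(triethylsilyloxy)methyl]oxolan-2-one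
Conditions: (S)-1-methyl-3,3-diphenyltetrahydro-1H,3H-pyrrolo[1,2-c][1,3,2]oxazaborole (cat.), catecholborane, toluene, −78 °C
Reagents that add atoms: none
Why: Corey–Bakshi–Shibata reduction; the α-methyl alkenyl group acts as the large substituent and the CH2 chain as the small one, so the S catalyst should give the 4R carbinol under reagent control. Catecholborane avoids hydroboration and 1,4-reduction.

Step 13
Reactants: 17 (3R)-allylic alcohol
Product: 18 (4R,5S)-5-[(1Z,3R)-3-(tert-butyldimethylsilyloxy)-5-[(4-methoxyphenyl)methoxy]-2-methylpent-1-en-1-yl]-4-(triethylsilyloxy)-4-[(triethylsilyloxy)methyl]oxolan-2-one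
Conditions: t-BuMe2SiOTf, 2,6-lutidine, CH2Cl2, −78 °C
Reagents that add atoms: tert-butyldimethylsilyl trifluoromethanesulfonate, CC(C)(C)[Si](C)(C)OS(=O)(=O)C(F)(F)F
Why: Silylation of the secondary allylic hydroxyl; the silyl ether (not an acetate) is what later keeps the C2 aldehyde and the C2 alkoxide free of elimination and acyl transfer.

Step 14
Reactants: 18 lactone with unsubstituted C17
Product: 20 (3S,4R,5S)-3-methyl lactone (methyl cis to the silyloxymethyl group; 17-epi), via lithium enolate 19 (not isolated)
Conditions: LiN(i-Pr)2, THF, −78 °C; then MeI, −78 to −50 °C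
Reagents that add atoms: iodomethane, CI
Why: Lactone enolate alkylation; with the alkenyl group pseudoequatorial the C8–O bond is pseudoaxial, so iodomethane enters anti to it and the methyl ends up cis to C9. This is the wrong C17 epimer and is corrected in step 15; low temperature and short time keep the β-silyloxy enolate from eliminating.

Step 15
Reactants: 20 (3S,4R,5S)-3-methyl lactone
Product: 22 (3R,4R,5S)-3-methyl lactone (methyl cis to the C8 silyloxy group), via lithium enolate 21 (not isolated)
Conditions: LiN(i-Pr)2, THF, −78 °C; then AcOH in THF, −78 °C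
Reagents that add atoms: none
Why: Kinetic protonation of the planar enolate on the same open face (anti to the pseudoaxial C8–O bond) puts hydrogen cis to C9 and the methyl cis to O8, i.e. 17R. This epimer should also be the less strained one once C9 carries ring A.

Step 16
Reactants: 22 (3R,4R,5S)-3-methyl lactone
Product: 23 (2S,3S,4R)-2-[(1Z,3R)-3-(tert-butyldimethylsilyloxy)-5-[(4-methoxyphenyl)methoxy]-2-methylpent-1-en-1-yl]-4-methyl-5-oxo-3-(triethylsilyloxy)oxolane-3-carbaldehyde
Conditions: (COCl)2, DMSO, CH2Cl2, −78 to −40 °C; then Et3N, −78 to 0 °C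
Reagents that add atoms: none
Why: Swern conditions convert a primary triethylsilyl ether directly into the aldehyde, while the tertiary triethylsilyl ether, the secondary silyl ether and the benzylic ether survive. The aldehyde has no α-hydrogen and cannot epimerise.

Step 17
Reactants: 24 4,4-dimethoxycyclohexa-2,5-dien-1-one
Product: 25 (5R)-4,4-dimethoxy-5-methylcyclohex-2-en-1-one
Conditions: Me2Zn, Cu(OTf)2 (cat.), (S)-1,1'-binaphthyl-2,2'-diyl N,N-bis[(R)-1-phenylethyl]phosphoramidite (cat.), toluene, −25 °C; aq. NH4Cl
Reagents that add atoms: dimethylzinc, C[Zn]C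
Why: Copper-catalysed enantioselective conjugate addition of a dialkylzinc to a 4,4-dialkoxycyclohexadienone; the two faces of each enone arm are enantiotopic, so the ligand alone sets the methyl-bearing centre, and the zinc enolate formed is no longer an acceptor. The product must be kept away from acid, which would eliminate methanol and aromatise it.

Step 18
Reactants: 25 (5R)-4,4-dimethoxy-5-methylcyclohex-2-en-1-one; 23 lactone aldehyde
Product: 28 (5R,6S)-6-[(S)-hydroxy(lactone unit)methyl]-4,4-dimethoxy-5-methylcyclohex-2-en-1-one (C9–C10 aldol), via lithium dienolate 26 (not isolated), via titanium dienolate 27 (not isolated)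
Conditions: LiN(i-Pr)2, THF, −78 °C; ClTi(Oi-Pr)3, −78 to −40 °C; then 23, −78 °C
Reagents that add atoms: none
Why: Deprotonation of the enone can only occur at C10, because the other α-carbon is vinylic, so the enolate is regiodefined. The triisopropoxytitanium enolate of a cyclic ketone is the known way to a syn aldol from an enolate of fixed E geometry: the aldehyde adds trans to the neighbouring methyl group (C10) and the syn transition state then fixes C9. The aldehyde's own α-centre is quaternary with two similar ring carbons and should exert little opposing bias.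

Step 19
Reactants: 28 aldol enone
Product: 29 (2S,3R)-2-[(S)-hydroxy(lactone unit)methyl]-4,4-dimethoxy-3-methylcyclohexan-1-one
Conditions: [(Ph3P)CuH]6, benzene/THF, H2O (2 equiv), rt
Reagents that add atoms: none
Why: Conjugate reduction with the hexameric copper hydride delivers hydride only to the enone β-carbon (C13) under neutral conditions; the β-hydroxy ketone, lactone, silyl ethers and the isolated trisubstituted olefin are not affected.

Step 20
Reactants: 29 saturated β-hydroxy ketone
Product: 30 (S)-[(1R,2R)-3,3-dimethoxy-2-methyl-6-methylidenecyclohexyl](lactone unit)methanol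
Conditions: Cp2Ti(μ-Cl)(μ-CH2)AlMe2 (excess), pyridine, THF/toluene, −40 to 0 °C
Reagents that add atoms: Tebbe reagent (μ-chloro-μ-methylene-bis(cyclopentadienyl)titanium dimethylaluminium), C[Al-]1(C)C[Ti]([Cl+]1)(C1C=CC=C1)C1C=CC=C1
Why: Tebbe methylenation is not basic, so retro-aldol cleavage, epimerisation at C10 and β-elimination of O9 are avoided. At low temperature the ketone reacts well before the lactone; the excess allows for the free hydroxyl.

Step 21
Reactants: 30 homoallylic alcohol
Product: 31 (S)-[(1R,2R)-3,3-dimethoxy-2-methyl-6-methylidenecyclohexyl](lactone unit)methyl acetate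
Conditions: Ac2O, DMAP, pyridine, CH2Cl2, rt
Reagents that add atoms: acetic anhydride, CC(=O)OC(C)=O
Why: DMAP-catalysed acetylation of the hindered C9 hydroxyl. It is done only now, when C11 is no longer a ketone, so a β-acetoxy ketone that could eliminate is never formed.

Step 22
Reactants: 31 C9 acetate with C14 dimethyl ketal
Product: 32 (S)-[(1R,2R)-2-methyl-6-methylidene-3-oxocyclohexyl](lactone unit)methyl acetate
Conditions: pyridinium p-toluenesulfonate (cat.), acetone/H2O, rt
Reagents that add atoms: water, O
Why: Dimethyl ketals of ketones hydrolyse under very mild acid, which the tertiary triethylsilyl ether, the secondary silyl ether, the benzylic ether and the exocyclic methylene tolerate. C1 becomes epimerisable, which does not matter.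

Step 23
Reactants: 32 C14 ketone
Product: 34 (S)-[(1R,2R)-2-bromo-2-methyl-6-methylidene-3-oxocyclohexyl](lactone unit)methyl acetate, via C14=C1 trimethylsilyl enol ether 33 (not isolated)
Conditions: Me3SiOTf, Et3N, CH2Cl2, 0 °C to rt; then N-bromosuccinimide, THF, −78 °C
Reagents that add atoms: N-bromosuccinimide, O=C1CCC(=O)N1Br
Why: Under silyl triflate/amine conditions the enol silanes equilibrate through the ammonium triflate toward the more substituted C14=C1 isomer, and N-bromosuccinimide brominates a silyl enol ether far faster than any of the three alkenes. Bromine should enter anti to the C9 arm; the other epimer would be equally useful.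

Step 24
Reactants: 34 bromo ketone with C2 benzylic ether
Product: 35 bromo ketone with free C2 hydroxyl
Conditions: 2,3-dichloro-5,6-dicyano-1,4-benzoquinone, CH2Cl2/pH 7 buffer, 0 °C
Reagents that add atoms: none
Why: Oxidative cleavage of the 4-methoxybenzyl ether under buffered conditions; silyl ethers, acetate, lactone and the tertiary bromide are inert to the quinone.

Step 25
Reactants: 35 bromo ketone alcohol
Product: 36 (S)-[(1R,2R)-2-bromo-2-methyl-6-methylidene-3-oxocyclohexyl][(2S,3S,4R)-2-[(1Z,3R)-3-(tert-butyldimethylsilyloxy)-2-methyl-5-oxopent-1-en-1-yl]-4-methyl-5-oxo-3-(triethylsilyloxy)oxolan-3-yl]methyl acetate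
Conditions: Dess–Martin periodinane, pyridine, CH2Cl2, 0 °C
Reagents that add atoms: none
Why: Neutral oxidation of the primary alcohol to the C2 aldehyde; no base is present that could dehydrobrominate the ketone or eliminate the β-silyloxy group.

Step 26
Reactants: 36 ring A 1-bromo-14-ketone with C2 aldehyde
Product: 38 ten-membered β-hydroxy ketone (C2 hydroxyl; C14 ketone; C4 tert-butyldimethylsilyl ether; C8 triethylsilyl ether; C9 acetate), via samarium enolate 37 (not isolated)
Conditions: SmI2 (2.5 equiv), THF, −78 °C, slow addition of 36 (final 0.002 M)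
Reagents that add atoms: none
Why: Two single-electron transfers from SmI2 cleave the C1–Br bond and give the trivalent samarium enolate 37 at the fully substituted carbon, identical from either bromide epimer; it adds to the tethered C2 aldehyde and forms C1–C2. The closest known reaction type is the SmI2-mediated intramolecular Reformatsky-type aldol of α-bromo ketones with aldehydes, which has been used to close eight-membered and larger carbocycles. The ten-membered ring closes in the 10-(enolexo)-exo-trig mode, C1 being the only enolate carbon inside the new ring. C1 is controlled by the C9 arm on C10: allylic strain with the C11 methylene and the C1 methyl holds that arm pseudoaxial, so the aldehyde should attack the opposite enolate face and give the trans ring fusion. C2 is controlled by a chair transition state in which samarium bridges the enolate and aldehyde oxygens; the methyl group is cis to the enolate oxygen, which gives methyl and hydroxyl syn, i.e. 2S. The samarium aldolate is chelated and can revert, so the trans-fused chelate should accumulate. The step needs C–Br reduction to outrun reduction of the aldehyde, the esters and the lactone; a tertiary α-bromo ketone is reduced at −78 °C well before these. High dilution suppresses intermolecular aldol, the C8 silyl ether removes the only internal proton source, and the C4 silyl ether excludes elimination and acyl transfer at the new alkoxide.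

Step 27
Reactants: 38 ten-membered β-hydroxy ketone
Product: 39 C2 isobutyrate with free 14α-hydroxyl (C4 and C8 silyl ethers retained)
Conditions: i-PrCHO (excess), SmI2 (cat.), THF, −10 °C
Reagents that add atoms: 2-methylpropanal, CC(C)C=O
Why: Evans–Tishchenko reduction: the samarium-bound hemiacetal of the C2 hydroxyl with isobutyraldehyde transfers its hydride intramolecularly to the C14 ketone through a six-membered transition state, giving the 1,3-anti diol with the acyl group on the original hydroxyl oxygen. This is exactly the O2 isobutyrate and 14S carbinol of 41, and it differentiates O2 from O14 in the same step.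

Step 28
Reactants: 39 C2 isobutyrate with C4 and C8 silyl ethers
Product: 40 4,14-di-O-deacetyl derivative of 41 (free hydroxyls at C4, C8 and C14)
Conditions: HF·pyridine, pyridine, THF, 0 °C to rt
Reagents that add atoms: none
Why: Buffered hydrogen fluoride removes both the secondary tert-butyldimethylsilyl and the tertiary triethylsilyl ether; the mildly acidic medium does not promote acyl migration among O2, O4 and O14.

Step 29
Reactants: 40 triol
Product: 41 CNP0189561.1
Conditions: Ac2O, pyridine, DMAP (cat.), CH2Cl2, 0 °C to rt
Reagents that add atoms: acetic anhydride, CC(=O)OC(C)=O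
Why: The two secondary hydroxyls (C4 allylic, C14 axial) are acetylated; the tertiary C8 hydroxyl, flanked by three substituted carbons, should not react under these conditions.

## Compound list

In the names, "chain P" is (1Z,3R)-3-(tert-butyldimethylsilyloxy)-5-[(4-methoxyphenyl)methoxy]-2-methylpent-1-en-1-yl, and "unit Q" is (2S,4R)-2-(chain P)-4-methyl-5-oxo-3-(triethylsilyloxy)oxolan-3-yl, with the C3 descriptor given each time.

1 | but-2-yn-1-ol | CC#CCO | starting material
2 | sodium 2,2-bis(2-methoxyethoxy)-3-methyl-2,5-dihydro-1,2-oxaaluminol-2-uide | CC1=CCO[Al-]1(OCCOC)OCCOC.[Na+] | intermediate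
3 | (2Z)-3-iodobut-2-en-1-ol | C/C(I)=C/CO | intermediate
4 | (2Z)-3-iodobut-2-enal | C/C(I)=C/C=O | intermediate
5 | triethyl phosphonoacetate | CCOC(=O)CP(=O)(OCC)OCC | starting material
6 | tert-butyl bromoacetate | CC(C)(C)OC(=O)CBr | starting material
7 | 4-tert-butyl 1-ethyl 2-(diethoxyphosphoryl)butanedioate (racemic) | CCOC(=O)C(CC(=O)OC(C)(C)C)P(=O)(OCC)OCC | intermediate
8 | 4-tert-butyl 1-ethyl (2E)-2-[(2Z)-3-iodobut-2-en-1-ylidene]butanedioate | CCOC(=O)/C(CC(=O)OC(C)(C)C)=C/C=C(C)\I | intermediate
9 | tert-butyl (3E,5Z)-3-(hydroxymethyl)-6-iodohepta-3,5-dienoate | OC/C(CC(=O)OC(C)(C)C)=C/C=C(C)\I | intermediate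
10 | tert-butyl 2-[(2R,3R)-2-(hydroxymethyl)-3-[(1Z)-2-iodoprop-1-en-1-yl]oxiran-2-yl]acetate | OC[C@@]1(CC(=O)OC(C)(C)C)O[C@@H]1/C=C(C)\I | intermediate
11 | (4R,5S)-4-hydroxy-4-(hydroxymethyl)-5-[(1Z)-2-iodoprop-1-en-1-yl]oxolan-2-one | OC[C@]1(O)CC(=O)O[C@H]1/C=C(C)\I | intermediate
12 | (4R,5S)-5-[(1Z)-2-iodoprop-1-en-1-yl]-4-(triethylsilyloxy)-4-[(triethylsilyloxy)methyl]oxolan-2-one | CC[Si](CC)(CC)OC[C@]1(O[Si](CC)(CC)CC)CC(=O)O[C@H]1/C=C(C)\I | intermediate
13 | 3-[(4-methoxyphenyl)methoxy]propan-1-ol | COc1ccc(COCCCO)cc1 | starting material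
14 | 3-[(4-methoxyphenyl)methoxy]propanal | COc1ccc(COCCC=O)cc1 | intermediate
15 | (4R,5S)-5-[(1Z,3RS)-3-hydroxy-5-[(4-methoxyphenyl)methoxy]-2-methylpent-1-en-1-yl]-4-(triethylsilyloxy)-4-[(triethylsilyloxy)methyl]oxolan-2-one (both C4 epimers) | CC[Si](CC)(CC)OC[C@]1(O[Si](CC)(CC)CC)CC(=O)O[C@H]1/C=C(C)\C(O)CCOCc1ccc(OC)cc1 | intermediate
16 | (4R,5S)-5-[(1Z)-5-[(4-methoxyphenyl)methoxy]-2-methyl-3-oxopent-1-en-1-yl]-4-(triethylsilyloxy)-4-[(triethylsilyloxy)methyl]oxolan-2-one | CC[Si](CC)(CC)OC[C@]1(O[Si](CC)(CC)CC)CC(=O)O[C@H]1/C=C(C)\C(=O)CCOCc1ccc(OC)cc1 | intermediate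
17 | (4R,5S)-5-[(1Z,3R)-3-hydroxy-5-[(4-methoxyphenyl)methoxy]-2-methylpent-1-en-1-yl]-4-(triethylsilyloxy)-4-[(triethylsilyloxy)methyl]oxolan-2-one | CC[Si](CC)(CC)OC[C@]1(O[Si](CC)(CC)CC)CC(=O)O[C@H]1/C=C(C)\[C@H](O)CCOCc1ccc(OC)cc1 | intermediate
18 | (4R,5S)-5-(chain P)-4-(triethylsilyloxy)-4-[(triethylsilyloxy)methyl]oxolan-2-one | CC[Si](CC)(CC)OC[C@]1(O[Si](CC)(CC)CC)CC(=O)O[C@H]1/C=C(C)\[C@H](O[Si](C)(C)C(C)(C)C)CCOCc1ccc(OC)cc1 | intermediate
19 | lithium enolate of 18 (lithium (4R,5S)-5-(chain P)-4-(triethylsilyloxy)-4-[(triethylsilyloxy)methyl]-4,5-dihydrofuran-2-olate) | CC[Si](CC)(CC)OC[C@]1(O[Si](CC)(CC)CC)C=C(O[Li])O[C@H]1/C=C(C)\[C@H](O[Si](C)(C)C(C)(C)C)CCOCc1ccc(OC)cc1 | intermediate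
20 | (3S,4R,5S)-5-(chain P)-3-methyl-4-(triethylsilyloxy)-4-[(triethylsilyloxy)methyl]oxolan-2-one (17-epi) | CC[Si](CC)(CC)OC[C@]1(O[Si](CC)(CC)CC)[C@H](C)C(=O)O[C@H]1/C=C(C)\[C@H](O[Si](C)(C)C(C)(C)C)CCOCc1ccc(OC)cc1 | intermediate
21 | lithium enolate of 20 (3-methyl-4,5-dihydrofuran-2-olate) | CC[Si](CC)(CC)OC[C@]1(O[Si](CC)(CC)CC)C(C)=C(O[Li])O[C@H]1/C=C(C)\[C@H](O[Si](C)(C)C(C)(C)C)CCOCc1ccc(OC)cc1 | intermediate
22 | (3R,4R,5S)-5-(chain P)-3-methyl-4-(triethylsilyloxy)-4-[(triethylsilyloxy)methyl]oxolan-2-one | CC[Si](CC)(CC)OC[C@]1(O[Si](CC)(CC)CC)[C@@H](C)C(=O)O[C@H]1/C=C(C)\[C@H](O[Si](C)(C)C(C)(C)C)CCOCc1ccc(OC)cc1 | intermediate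
23 | (2S,3S,4R)-2-(chain P)-4-methyl-5-oxo-3-(triethylsilyloxy)oxolane-3-carbaldehyde | O=C[C@]1(O[Si](CC)(CC)CC)[C@@H](C)C(=O)O[C@H]1/C=C(C)\[C@H](O[Si](C)(C)C(C)(C)C)CCOCc1ccc(OC)cc1 | intermediate
24 | 4,4-dimethoxycyclohexa-2,5-dien-1-one | COC1(OC)C=CC(=O)C=C1 | starting material
25 | (5R)-4,4-dimethoxy-5-methylcyclohex-2-en-1-one | O=C1C=CC(OC)(OC)[C@H](C)C1 | intermediate
26 | lithium (5R)-4,4-dimethoxy-5-methylcyclohexa-1,5-dien-1-olate (enolate carbon C10) | [Li]OC1=C[C@@H](C)C(OC)(OC)C=C1 | intermediate
27 | triisopropoxytitanium enolate of 25 | CC(C)O[Ti](OC(C)C)(OC(C)C)OC1=C[C@@H](C)C(OC)(OC)C=C1 | intermediate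
28 | (5R,6S)-6-[(S)-hydroxy(unit Q, 3R)methyl]-4,4-dimethoxy-5-methylcyclohex-2-en-1-one | O=C1C=CC(OC)(OC)[C@H](C)[C@H]1[C@H](O)[C@]2(O[Si](CC)(CC)CC)[C@@H](C)C(=O)O[C@H]2/C=C(C)\[C@H](O[Si](C)(C)C(C)(C)C)CCOCc1ccc(OC)cc1 | intermediate
29 | (2S,3R)-2-[(S)-hydroxy(unit Q, 3R)methyl]-4,4-dimethoxy-3-methylcyclohexan-1-one | O=C1CCC(OC)(OC)[C@H](C)[C@H]1[C@H](O)[C@]2(O[Si](CC)(CC)CC)[C@@H](C)C(=O)O[C@H]2/C=C(C)\[C@H](O[Si](C)(C)C(C)(C)C)CCOCc1ccc(OC)cc1 | intermediate
30 | (S)-[(1R,2R)-3,3-dimethoxy-2-methyl-6-methylidenecyclohexyl](unit Q, 3R)methanol | C=C1CCC(OC)(OC)[C@H](C)[C@H]1[C@H](O)[C@]2(O[Si](CC)(CC)CC)[C@@H](C)C(=O)O[C@H]2/C=C(C)\[C@H](O[Si](C)(C)C(C)(C)C)CCOCc1ccc(OC)cc1 | intermediate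
31 | (S)-[(1R,2R)-3,3-dimethoxy-2-methyl-6-methylidenecyclohexyl](unit Q, 3S)methyl acetate | C=C1CCC(OC)(OC)[C@H](C)[C@H]1[C@H](OC(C)=O)[C@]2(O[Si](CC)(CC)CC)[C@@H](C)C(=O)O[C@H]2/C=C(C)\[C@H](O[Si](C)(C)C(C)(C)C)CCOCc1ccc(OC)cc1 | intermediate
32 | (S)-[(1R,2R)-2-methyl-6-methylidene-3-oxocyclohexyl](unit Q, 3S)methyl acetate (C1 of 41 epimerisable) | C=C1CCC(=O)[C@H](C)[C@H]1[C@H](OC(C)=O)[C@]2(O[Si](CC)(CC)CC)[C@@H](C)C(=O)O[C@H]2/C=C(C)\[C@H](O[Si](C)(C)C(C)(C)C)CCOCc1ccc(OC)cc1 | intermediate
33 | (S)-[(1S)-2-methyl-6-methylidene-3-(trimethylsilyloxy)cyclohex-2-en-1-yl](unit Q, 3S)methyl acetate | C=C1CCC(O[Si](C)(C)C)=C(C)[C@H]1[C@H](OC(C)=O)[C@]2(O[Si](CC)(CC)CC)[C@@H](C)C(=O)O[C@H]2/C=C(C)\[C@H](O[Si](C)(C)C(C)(C)C)CCOCc1ccc(OC)cc1 | intermediate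
34 | (S)-[(1R,2R)-2-bromo-2-methyl-6-methylidene-3-oxocyclohexyl](unit Q, 3S)methyl acetate | C=C1CCC(=O)[C@](C)(Br)[C@H]1[C@H](OC(C)=O)[C@]2(O[Si](CC)(CC)CC)[C@@H](C)C(=O)O[C@H]2/C=C(C)\[C@H](O[Si](C)(C)C(C)(C)C)CCOCc1ccc(OC)cc1 | intermediate
35 | analogue of 34 in which the chain is (1Z,3R)-3-(tert-butyldimethylsilyloxy)-5-hydroxy-2-methylpent-1-en-1-yl | C=C1CCC(=O)[C@](C)(Br)[C@H]1[C@H](OC(C)=O)[C@]2(O[Si](CC)(CC)CC)[C@@H](C)C(=O)O[C@H]2/C=C(C)\[C@H](O[Si](C)(C)C(C)(C)C)CCO | intermediate
36 | (S)-[(1R,2R)-2-bromo-2-methyl-6-methylidene-3-oxocyclohexyl][(2S,3S,4R)-2-[(1Z,3R)-3-(tert-butyldimethylsilyloxy)-2-methyl-5-oxopent-1-en-1-yl]-4-methyl-5-oxo-3-(triethylsilyloxy)oxolan-3-yl]methyl acetate | C=C1CCC(=O)[C@](C)(Br)[C@H]1[C@H](OC(C)=O)[C@]2(O[Si](CC)(CC)CC)[C@@H](C)C(=O)O[C@H]2/C=C(C)\[C@H](O[Si](C)(C)C(C)(C)C)CC=O | intermediate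
37 | diiodosamarium C14=C1 enolate of debrominated 36 (trivalent samarium) | C=C1CCC(O[Sm](I)I)=C(C)[C@H]1[C@H](OC(C)=O)[C@]2(O[Si](CC)(CC)CC)[C@@H](C)C(=O)O[C@H]2/C=C(C)\[C@H](O[Si](C)(C)C(C)(C)C)CC=O | intermediate
38 | 2-O-deisobutyryl-14-deacetoxy-14-oxo-4-O-deacetyl-4-O-(tert-butyldimethylsilyl)-8-O-(triethylsilyl) derivative of 41 (1S,2S,4R,5Z,7S,8S,9S,10S,17R) | C=C1CCC(=O)[C@]2(C)[C@@H](O)C[C@@H](O[Si](C)(C)C(C)(C)C)/C(C)=C\[C@@H]3OC(=O)[C@H](C)[C@@]3(O[Si](CC)(CC)CC)[C@@H](OC(C)=O)[C@@H]12 | intermediate
39 | 4,14-di-O-deacetyl-4-O-(tert-butyldimethylsilyl)-8-O-(triethylsilyl) derivative of 41 (C2 isobutyrate, free 14-hydroxyl; 1R,2S,4R,5Z,7S,8S,9S,10S,14S,17R) | C=C1CC[C@H](O)[C@]2(C)[C@@H](OC(=O)C(C)C)C[C@@H](O[Si](C)(C)C(C)(C)C)/C(C)=C\[C@@H]3OC(=O)[C@H](C)[C@@]3(O[Si](CC)(CC)CC)[C@@H](OC(C)=O)[C@@H]12 | intermediate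
40 | 4,14-di-O-deacetyl derivative of 41 (free hydroxyls at C4, C8, C14; 1R,2S,4R,5Z,7S,8S,9S,10S,14S,17R) | C=C1CC[C@H](O)[C@]2(C)[C@@H](OC(=O)C(C)C)C[C@@H](O)/C(C)=C\[C@@H]3OC(=O)[C@H](C)[C@@]3(O)[C@@H](OC(C)=O)[C@@H]12 | intermediate
41 | CNP0189561.1: trans-fused ring A/ten-membered ring lactone with 4,9,14-triacetoxy, 8-hydroxy, 2-(2-methylpropanoyloxy), 11(20)-methylene, 5Z olefin (1R,2S,4R,7S,8S,9S,10S,14S,17R) | C=C1CC[C@H](OC(C)=O)[C@]2(C)[C@@H](OC(=O)C(C)C)C[C@@H](OC(C)=O)/C(C)=C\[C@@H]3OC(=O)[C@H](C)[C@@]3(O)[C@@H](OC(C)=O)[C@@H]12 | target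

## Step count and least certain steps

Total: 29 steps. Longest linear sequence: 26 steps (steps 1, 2, 4–8, 10–16, 18–29, from 1).

Step 26 (key step). The samarium enolate may be protonated (simple debromination), or intermolecular aldol may compete with a slow ten-membered closure, because the enolate is tetrasubstituted and the ring is medium-sized. Closure may also occur on the enolate face syn to the C9 arm (cis fusion) or through a non-chelated transition state (C2 epimer), since the facial bias rests only on conformational preferences. Fallback (pre-formed enol silane and Lewis acid instead of a reductively generated metal enolate): set out from 32 and silylate under the same equilibrating conditions with t-BuMe2SiOTf/Et3N to give the C14=C1 tert-butyldimethylsilyl enol ether F1. Cleave the 4-methoxybenzyl ether with MgBr2·OEt2/Me2S, which spares enol silanes, to give the primary alcohol F2. Oxidise with Dess–Martin periodinane/pyridine to the enol silane aldehyde F3. Close the ring by an intramolecular Mukaiyama aldol (BF3·OEt2, CH2Cl2, −78 °C, high dilution, open transition state). After aqueous work-up the route is rejoined at 38.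

Step 18. The simple diastereoselection may be poor (anti instead of syn), or addition to the hindered α-quaternary aldehyde may be slow enough for retro-aldol to erode the result. The reason is that cyclic enolates have a fixed E geometry, which favours anti products in ordinary closed transition states. Fallback (open, metal-free transition state, made irreversible by silyl transfer): set out from 25 and trap the kinetic enolate (LiN(i-Pr)2, Me3SiCl) as the trimethylsilyl dienol ether F4. Combine it with 23 under catalysis by tris(dimethylamino)sulfonium difluorotrimethylsilicate, a fluoride-promoted aldol that is syn-selective whatever the enolate geometry, to give the O-silylated aldol F5. Mild hydrolysis (citric acid, MeOH/H2O) returns to 28.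

Step 23. Equilibration may not favour the C14=C1 enol silane enough (competing enolisation toward C13), which would give the regioisomeric bromide; the tetrasubstituted enol ether is strained against the C10 substituent. Fallback (bromination of the acid-equilibrated enol, no silyl enol ether): set out from 32 and treat with pyrrolidone hydrotribromide in THF. This reagent brominates ketones through the more substituted enol and is known to spare isolated alkenes. The route is rejoined directly at 34; no new compound is involved.

Step 15 (with step 14). Facial selectivity in the protonation of enolate 21 may be poor, because a proton is a small electrophile with an early transition state, and silanolate may be lost by β-elimination. Fallback (C–H bond made by catalytic hydrogenation of an exocyclic alkene instead of proton transfer): set out from 18, form the enolate and add Me2N=CH2 I to give the Mannich base F6. Quaternise with MeI and eliminate with NaHCO3 to the α-methylene lactone F7. Hydrogenate with H2 and RhCl(PPh3)3, which should add hydrogen to the exocyclic olefin on the face anti to the pseudoaxial silyloxy group and leave the trisubstituted olefin and the benzylic ether alone. The route is rejoined at 22.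

Step 27. Hydride transfer to the hindered C14 ketone may be slow, which would allow retro-aldol opening of the ring, and the isobutyryl group may migrate from O2 to O14 in the samarium-bound diol monoester, because the two oxygens are 1,3-related and both coordinated. Fallback (acylation first, then an external bulky hydride instead of internal delivery): set out from 38 and acylate O2 with isobutyric anhydride/DMAP to the keto ester F8. Reduce with LiBH(s-Bu)3 in THF at −78 °C, where equatorial attack should give the axial 14-alcohol, and quench with acetic acid at −78 °C. The route is rejoined at 39.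

## Further compounds

F1 | step 26 | (S)-[(1S)-3-(tert-butyldimethylsilyloxy)-2-methyl-6-methylidenecyclohex-2-en-1-yl](unit Q, 3S)methyl acetate | C=C1CCC(O[Si](C)(C)C(C)(C)C)=C(C)[C@H]1[C@H](OC(C)=O)[C@]2(O[Si](CC)(CC)CC)[C@@H](C)C(=O)O[C@H]2/C=C(C)\[C@H](O[Si](C)(C)C(C)(C)C)CCOCc1ccc(OC)cc1
F2 | step 26 | analogue of F1 with a free primary hydroxyl at C2 | C=C1CCC(O[Si](C)(C)C(C)(C)C)=C(C)[C@H]1[C@H](OC(C)=O)[C@]2(O[Si](CC)(CC)CC)[C@@H](C)C(=O)O[C@H]2/C=C(C)\[C@H](O[Si](C)(C)C(C)(C)C)CCO
F3 | step 26 | analogue of F1 with a C2 aldehyde | C=C1CCC(O[Si](C)(C)C(C)(C)C)=C(C)[C@H]1[C@H](OC(C)=O)[C@]2(O[Si](CC)(CC)CC)[C@@H](C)C(=O)O[C@H]2/C=C(C)\[C@H](O[Si](C)(C)C(C)(C)C)CC=O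
F4 | step 18 | [(5R)-4,4-dimethoxy-5-methylcyclohexa-1,5-dien-1-yl]oxy(trimethyl)silane | C[Si](C)(C)OC1=C[C@@H](C)C(OC)(OC)C=C1
F5 | step 18 | O9-trimethylsilyl ether of 28 | O=C1C=CC(OC)(OC)[C@H](C)[C@H]1[C@H](O[Si](C)(C)C)[C@]2(O[Si](CC)(CC)CC)[C@@H](C)C(=O)O[C@H]2/C=C(C)\[C@H](O[Si](C)(C)C(C)(C)C)CCOCc1ccc(OC)cc1
F0 | step 23 | none | none
F6 | step 15 | (4R,5S)-5-(chain P)-3-[(dimethylamino)methyl]-4-(triethylsilyloxy)-4-[(triethylsilyloxy)methyl]oxolan-2-one | CC[Si](CC)(CC)OC[C@]1(O[Si](CC)(CC)CC)C(CN(C)C)C(=O)O[C@H]1/C=C(C)\[C@H](O[Si](C)(C)C(C)(C)C)CCOCc1ccc(OC)cc1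
F7 | step 15 | (4R,5S)-5-(chain P)-3-methylidene-4-(triethylsilyloxy)-4-[(triethylsilyloxy)methyl]oxolan-2-one | CC[Si](CC)(CC)OC[C@]1(O[Si](CC)(CC)CC)C(=C)C(=O)O[C@H]1/C=C(C)\[C@H](O[Si](C)(C)C(C)(C)C)CCOCc1ccc(OC)cc1
F8 | step 27 | 2-O-isobutyryl derivative of 38 (C14 ketone) | C=C1CCC(=O)[C@]2(C)[C@@H](OC(=O)C(C)C)C[C@@H](O[Si](C)(C)C(C)(C)C)/C(C)=C\[C@@H]3OC(=O)[C@H](C)[C@@]3(O[Si](CC)(CC)CC)[C@@H](OC(C)=O)[C@@H]12
A1 | alternative 1 | 2-(tert-butyldimethylsilyloxy)-6-[(tert-butyldiphenylsilyloxy)methyl]-5-[(4-methoxybenzyloxy)methyl]-1-methylcyclohex-3-ene-1-carbaldehyde (C1, C10, C14 as in 41) | O=C[C@@]1(C)[C@@H](O[Si](C)(C)C(C)(C)C)C=C[C@@H](COCc2ccc(OC)cc2)[C@@H]1CO[Si](c2ccccc2)(c2ccccc2)C(C)(C)C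
A2 | alternative 2 | 9-O-deacetyl-9-O-(tert-butyldimethylsilyl) derivative of 41 | C=C1CC[C@H](OC(C)=O)[C@]2(C)[C@@H](OC(=O)C(C)C)C[C@@H](OC(C)=O)/C(C)=C\[C@@H]3OC(=O)[C@H](C)[C@@]3(O)[C@@H](O[Si](C)(C)C(C)(C)C)[C@@H]12
A3 | alternative 3 | 11-(tert-butyldimethylsilyloxy)-1-methylbicyclo[8.4.0]tetradec-5-ene-2,9,14-trione (locants of 41, Z olefin, trans fusion) | O=C1CC[C@@H](O[Si](C)(C)C(C)(C)C)[C@H]2[C@@]1(C)C(=O)CC/C=C\CCC2=O
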